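**Strategy.** Everything rests on opening ring B, the central arene (B1 O–ring A, B2 methyl, B3 methoxy, B5 isopropyl, B6 O–quinone), at two adjacent bonds, B5–isopropyl and B6–oxygen. Because B1–B3 form a symmetric 2-methylresorcinol diether and B6 lies beside the B1 oxygen, a methoxy-flanked aryne across B5–B6 can be made without ambiguity from 5-chloro-1,3-dimethoxy-2-methylbenzene; in one flask it should take isopropyl at B5 and boron at B6. Boron then becomes the B6 hydroxyl, which directs cleavage of the B1 methyl ether; ring A is attached at B1 as an iodonium-derived aryl and ring C by displacement of bromide from a bromothymoquinone.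

Key step: step 2

Remark: the target has no stereocentre; it is assumed that one equivalent of base ionises catechol 13 mainly at the B1 hydroxyl (meta to methoxy, beside methyl), as its higher acidity and lower hindrance suggest.

**Step 1**
Reactants: 1 1-chloro-3,5-dimethoxybenzene; 2 iodomethane
Product: 4 5-chloro-1,3-dimethoxy-2-methylbenzene, via aryllithium 3 (not isolated)
Conditions: n-BuLi, THF, 0 °C; MeI, 0 °C to rt
Reagents that add atoms: iodomethane (2), CI
Why: Directed ortho-lithiation takes the hydrogen held between the two methoxy groups (double coordination of lithium), the aryllithium has chlorine para and so cannot eliminate, and SN2 methylation with MeI should give the symmetric chloroarene.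

**Step 2**
Reactants: 4 5-chloro-1,3-dimethoxy-2-methylbenzene; 5 isopropylmagnesium chloride
Product: 10 (6-isopropyl-2,4-dimethoxy-3-methylphenyl)boronic acid, via aryllithium 6 (not isolated), via aryne 7 (not isolated), via arylmagnesium chloride 8 (not isolated), via dimethyl boronate 9 (not isolated)
Conditions: s-BuLi, THF, −78 °C; iPrMgCl (3 equiv), −78 to 50 °C; B(OMe)3, −78 °C to rt; aq. HCl (1 M), 0 °C
Reagents that add atoms: isopropylmagnesium chloride (5), CC(C)[Mg]Cl; trimethyl borate, COB(OC)OC; water, O
Why: s-BuLi removes one of the two equivalent ring hydrogens of 4, each acidified by a flanking methoxy group and chlorine, and the ortho-chloro organometallic loses LiCl on warming to give the single aryne 7 across B5–B6. The Grignard reagent then adds across the strained triple bond (carbomagnesiation), placing isopropyl on B5 and magnesium on B6, and B(OMe)3 captures arylmagnesium 8 so that hydrolysis delivers the boronic acid; the B5–C and B6–B bonds are thus made in one flask. The closest known reaction type is the addition of Grignard reagents to arynes generated from ortho-lithiated chloroarenes, followed by electrophilic quench of the new ortho-arylmagnesium. No ring is closed and no stereocentre is created. The step needs regioselective addition, which the B1 methoxy group secures: its inductive pull distorts the aryne so that the nucleophile attacks the distal carbon B5 and the negative charge builds up on B6, where magnesium is also held by the neighbouring oxygen, while the mirror symmetry of 4 rules out a second aryne. An excess of the Grignard reagent is used so that it, and not aryllithium 6, intercepts 7.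

**Step 3**
Reactants: 10 (6-isopropyl-2,4-dimethoxy-3-methylphenyl)boronic acid
Product: 11 6-isopropyl-2,4-dimethoxy-3-methylphenol
Conditions: H2O2 (30% aq.), EtOH, rt
Reagents that add atoms: hydrogen peroxide, OO
Why: Oxidative ipso-hydroxylation of an arylboronic acid, in which peroxide adds to boron and the aryl group shifts from boron to oxygen at the same carbon, should turn the boron placeholder into the B6 hydroxyl.

**Step 4**
Reactants: 11 6-isopropyl-2,4-dimethoxy-3-methylphenol
Product: 13 6-isopropyl-4-methoxy-3-methylbenzene-1,2-diol, via cyclic chloroborate 12 (not isolated)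
Conditions: BCl3, CH2Cl2, −78 to 0 °C; degassed H2O
Reagents that add atoms: none
Why: Chelation-assisted Lewis acid ether cleavage: the B6 phenol forms an aryloxydichloroborane that binds the adjacent, out-of-plane B1 methoxy oxygen in a five-membered chelate, so chloride should remove only that methyl group while the unchelated, conjugated B3 methoxy group stays.

**Step 5**
Reactants: 14 carvacrol; 2 iodomethane
Product: 15 4-isopropyl-2-methoxy-1-methylbenzene
Conditions: MeI, K2CO3, acetone, reflux
Reagents that add atoms: iodomethane (2), CI
Why: Williamson ether synthesis on the phenoxide of carvacrol.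

**Step 6**
Reactants: 15 4-isopropyl-2-methoxy-1-methylbenzene
Product: 18 bis(2-isopropyl-4-methoxy-5-methylphenyl)iodonium 4-methylbenzenesulfonate, via aryl iodide 16 (not isolated), via hydroxy(tosyloxy)iodoarene 17 (not isolated)
Conditions: I2, mCPBA, TsOH·H2O, CH2Cl2/CF3CH2OH, rt
Reagents that add atoms: iodine, II; 4-methylbenzenesulfonic acid, Cc1ccc(S(=O)(=O)O)cc1
Why: One-pot synthesis of a symmetric diaryliodonium salt: electrophilic iodination para to methoxy, oxidation of the aryl iodide to trivalent iodine, and electrophilic aromatic substitution of a second arene at the same para position.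

**Step 7**
Reactants: 13 6-isopropyl-4-methoxy-3-methylbenzene-1,2-diol; 18 bis(2-isopropyl-4-methoxy-5-methylphenyl)iodonium 4-methylbenzenesulfonate
Product: 19 6-isopropyl-2-(2-isopropyl-4-methoxy-5-methylphenoxy)-4-methoxy-3-methylphenol
Conditions: t-BuOK (1.0 equiv), THF, 0 °C; 18 (1.1 equiv), 0 to 40 °C, Ar
Reagents that add atoms: none
Why: Metal-free O-arylation of a phenoxide by a diaryliodonium salt (ligand coupling at trivalent iodine): one equivalent of base should place the charge on the more acidic B1 oxygen, which is also the less hindered site for the bulky ortho-isopropyl aryl, and the remaining B6 hydroxyl, flanked by isopropyl and aryloxy, should resist a second arylation.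

**Step 8**
Reactants: 20 4-chloro-2-isopropyl-5-methylphenol
Product: 21 2-bromo-4-chloro-6-isopropyl-3-methylphenol
Conditions: Br2 (1.05 equiv), AcOH, rt
Reagents that add atoms: bromine, BrBr
Why: Electrophilic aromatic bromination can only occur at the single free position ortho to the hydroxyl group, since para is blocked by chlorine, which fixes bromine beside the methyl group.

**Step 9**
Reactants: 21 2-bromo-4-chloro-6-isopropyl-3-methylphenol
Product: 22 3-bromo-5-isopropyl-2-methylcyclohexa-2,5-diene-1,4-dione
Conditions: CrO3, AcOH/H2O, rt
Reagents that add atoms: chromium trioxide, O=[Cr](=O)=O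
Why: Chromic acid oxidation of a para-halophenol to the para-quinone with loss of the para halogen as HCl (oxidative dehalogenation) should give the bromoquinone with bromine on the carbon next to methyl and no regiochemical ambiguity.

**Step 10**
Reactants: 19 6-isopropyl-2-(2-isopropyl-4-methoxy-5-methylphenoxy)-4-methoxy-3-methylphenol; 22 3-bromo-5-isopropyl-2-methylcyclohexa-2,5-diene-1,4-dione
Product: 23 3-[6-isopropyl-2-(2-isopropyl-4-methoxy-5-methylphenoxy)-4-methoxy-3-methylphenoxy]-5-isopropyl-2-methylcyclohexa-2,5-diene-1,4-dione
Conditions: Cs2CO3, MeCN, 0 °C to rt, Ar, dark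
Reagents that add atoms: none
Why: Addition–elimination (vinylogous acyl substitution) of the phenoxide at the bromine-bearing quinone carbon should form the aryl quinonyl ether, and ring B has no free ortho or para carbon that could compete by C-attack.

**Compound list**
1 | 1-chloro-3,5-dimethoxybenzene | COc1cc(Cl)cc(OC)c1 | starting material
2 | iodomethane | CI | starting material
3 | (4-chloro-2,6-dimethoxyphenyl)lithium | [Li]c1c(OC)cc(Cl)cc1OC | intermediate (not isolated)
4 | 5-chloro-1,3-dimethoxy-2-methylbenzene | COc1cc(Cl)cc(OC)c1C | intermediate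
5 | isopropylmagnesium chloride | CC(C)[Mg]Cl | starting material
6 | (6-chloro-2,4-dimethoxy-3-methylphenyl)lithium | [Li]c1c(Cl)cc(OC)c(C)c1OC | intermediate (not isolated)
7 | 1,2-didehydro-3,5-dimethoxy-4-methylbenzene (aryne) | COC1=C(C)C(OC)=CC#C1 | intermediate (not isolated)
8 | (6-isopropyl-2,4-dimethoxy-3-methylphenyl)magnesium chloride | COc1cc(C(C)C)c([Mg]Cl)c(OC)c1C | intermediate (not isolated)
9 | dimethyl (6-isopropyl-2,4-dimethoxy-3-methylphenyl)boronate | COB(OC)c1c(C(C)C)cc(OC)c(C)c1OC | intermediate (not isolated)
10 | (6-isopropyl-2,4-dimethoxy-3-methylphenyl)boronic acid | COc1cc(C(C)C)c(B(O)O)c(OC)c1C | intermediate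
11 | 6-isopropyl-2,4-dimethoxy-3-methylphenol | COc1cc(C(C)C)c(O)c(OC)c1C | intermediate
12 | 2-chloro-4-isopropyl-6-methoxy-7-methyl-1,3,2-benzodioxaborole | COc1cc(C(C)C)c2OB(Cl)Oc2c1C | intermediate (not isolated)
13 | 6-isopropyl-4-methoxy-3-methylbenzene-1,2-diol | COc1cc(C(C)C)c(O)c(O)c1C | intermediate
14 | carvacrol (5-isopropyl-2-methylphenol) | Cc1ccc(C(C)C)cc1O | starting material
15 | 4-isopropyl-2-methoxy-1-methylbenzene | COc1cc(C(C)C)ccc1C | intermediate
16 | 1-iodo-2-isopropyl-4-methoxy-5-methylbenzene | COc1cc(C(C)C)c(I)cc1C | intermediate (not isolated)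
17 | 1-[hydroxy(tosyloxy)-λ3-iodanyl]-2-isopropyl-4-methoxy-5-methylbenzene | COc1cc(C(C)C)c(I(O)OS(=O)(=O)c2ccc(C)cc2)cc1C | intermediate (not isolated)
18 | bis(2-isopropyl-4-methoxy-5-methylphenyl)iodonium 4-methylbenzenesulfonate | COc1cc(C(C)C)c([I+]c2cc(C)c(OC)cc2C(C)C)cc1C.Cc1ccc(S(=O)(=O)[O-])cc1 | intermediate
19 | 6-isopropyl-2-(2-isopropyl-4-methoxy-5-methylphenoxy)-4-methoxy-3-methylphenol | COc1cc(C(C)C)c(Oc2c(C)c(OC)cc(C(C)C)c2O)cc1C | intermediate
20 | 4-chloro-2-isopropyl-5-methylphenol (chlorothymol) | Cc1cc(O)c(C(C)C)cc1Cl | starting material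
21 | 2-bromo-4-chloro-6-isopropyl-3-methylphenol | Cc1c(Cl)cc(C(C)C)c(O)c1Br | intermediate
22 | 3-bromo-5-isopropyl-2-methylcyclohexa-2,5-diene-1,4-dione | CC1=C(Br)C(=O)C(C(C)C)=CC1=O | intermediate
23 | 3-[6-isopropyl-2-(2-isopropyl-4-methoxy-5-methylphenoxy)-4-methoxy-3-methylphenoxy]-5-isopropyl-2-methylcyclohexa-2,5-diene-1,4-dione | COc1cc(C(C)C)c(Oc2c(C)c(OC)cc(C(C)C)c2OC2=C(C)C(=O)C=C(C(C)C)C2=O)cc1C | target

Total step count: 10. Longest linear sequence: 6 steps (steps 1, 2, 3, 4, 7, 10).

**Steps most likely to fail**

1. Step 2. What may go wrong: transfer of a β-hydride from the secondary Grignard reagent to the aryne (reduction in place of C–C bond formation), attack of still unreacted aryllithium on the aryne, or sluggish loss of chloride once lithium has been exchanged for magnesium. The fallback replaces the aryne by cross-coupling, halogenation and halogen–metal exchange; it sets out from 4 and returns at 10. Negishi coupling of 4 with iPrZnBr (Pd(OAc)2, CPhos, THF, rt) should give 5-isopropyl-1,3-dimethoxy-2-methylbenzene F1. Its two free ring positions are equivalent and doubly activated, so NBS (MeCN, 0 °C) should give 2-bromo-1-isopropyl-3,5-dimethoxy-4-methylbenzene F2. Bromine–lithium exchange (n-BuLi, THF, −78 °C) should give (6-isopropyl-2,4-dimethoxy-3-methylphenyl)lithium F3, which B(OMe)3 converts into boronate 9 and aqueous work-up into 10.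

2. Step 7. What may go wrong: insufficient discrimination between the two catechol oxygens, a second arylation, electron transfer from the catecholate to the iodonium salt, or base-induced aryne formation from the electron-rich iodonium salt. The fallback avoids the free catechol; it sets out from 11 and returns at 19. O-Alkylation of 11 with 2-bromopropane (K2CO3, DMF, 60 °C) should give 2-isopropoxy-1-isopropyl-3,5-dimethoxy-4-methylbenzene F4. NaSEt (DMF, 130 °C) should then remove the methyl of the B1 methoxy group, which is twisted out of conjugation by two ortho substituents and offers the better phenoxide leaving group, giving 2-isopropoxy-3-isopropyl-5-methoxy-6-methylphenol F5. Ullmann coupling of F5 with aryl iodide 16 (here made and isolated from 15 with NIS and catalytic CF3CO2H; coupling with CuI, picolinic acid, K3PO4, DMSO, 90 °C) should give 2-isopropoxy-1-isopropyl-3-(2-isopropyl-4-methoxy-5-methylphenoxy)-5-methoxy-4-methylbenzene F6. BCl3 (CH2Cl2, −78 to 0 °C) should cleave the secondary alkyl ether selectively and return 19.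

3. Step 10. What may go wrong: addition of the phenoxide at the unsubstituted quinone carbon, or single-electron oxidation of the electron-rich phenoxide by the quinone, in competition with substitution at the brominated carbon. The fallback uses conjugate addition and re-oxidation in place of substitution; it sets out from 19 and returns at 23. Phenol 19 is added under base catalysis (K2CO3, MeCN, rt) to commercial thymoquinone (CC1=CC(=O)C(C(C)C)=CC1=O), whose unsubstituted carbon beside methyl is the less hindered acceptor. This should give 2-[6-isopropyl-2-(2-isopropyl-4-methoxy-5-methylphenoxy)-4-methoxy-3-methylphenoxy]-6-isopropyl-3-methylbenzene-1,4-diol F7, which Ag2O (Et2O, rt) should oxidise to 23.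

**Further compounds**
F1 | step 2 | 5-isopropyl-1,3-dimethoxy-2-methylbenzene | COc1cc(C(C)C)cc(OC)c1C
F2 | step 2 | 2-bromo-1-isopropyl-3,5-dimethoxy-4-methylbenzene | COc1cc(C(C)C)c(Br)c(OC)c1C
F3 | step 2 | (6-isopropyl-2,4-dimethoxy-3-methylphenyl)lithium | COc1cc(C(C)C)c([Li])c(OC)c1C
F4 | step 7 | 2-isopropoxy-1-isopropyl-3,5-dimethoxy-4-methylbenzene | COc1cc(C(C)C)c(OC(C)C)c(OC)c1C
F5 | step 7 | 2-isopropoxy-3-isopropyl-5-methoxy-6-methylphenol | COc1cc(C(C)C)c(OC(C)C)c(O)c1C
F6 | step 7 | 2-isopropoxy-1-isopropyl-3-(2-isopropyl-4-methoxy-5-methylphenoxy)-5-methoxy-4-methylbenzene | COc1cc(C(C)C)c(Oc2c(C)c(OC)cc(C(C)C)c2OC(C)C)cc1C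
F7 | step 10 | 2-[6-isopropyl-2-(2-isopropyl-4-methoxy-5-methylphenoxy)-4-methoxy-3-methylphenoxy]-6-isopropyl-3-methylbenzene-1,4-diol | COc1cc(C(C)C)c(Oc2c(C)c(OC)cc(C(C)C)c2Oc2c(C)c(O)cc(C(C)C)c2O)cc1C
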